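The phloroglucinol A ring (C4a–C5–C6–C7–C8–C8a) is not bought but built onto a preformed, enantioenriched C ring. Its oxygens at C5 and C7 and the prenyl group at C8, next to O1-bearing C8a, map onto a 4-prenylated 1-methoxy-1,3-bis(silyloxy)diene, which is annulated to the enone C=C (pyranone C5=C6) of an (S)-2-aryl-5-bromo-2,3-dihydropyran-4-one. One operation forms C8–C8a and C4a–C5, and loss of HBr and methanol aromatises, so prenyl can only sit at C8. The aryl oxygen is carried as an acetate, not a silyl ether, to keep the benzylic C2–O1 bond from ionising.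

Key step: step 6

Assumption: (S)-BINOL–Ti(IV) is taken to give the (S)-dihydropyranone, by analogy with its facial preference for aromatic aldehydes in additions of this type; if the sense proves opposite, (R)-BINOL is used with no other change.

Step 1
Reactants: 1 vanillin acetate (4-formyl-2-methoxyphenyl acetate); 2 (E)-1-methoxy-3-(trimethylsilyloxy)buta-1,3-diene
Product: 4 2-methoxy-4-[(2S)-4-oxo-3,4-dihydro-2H-pyran-2-yl]phenyl acetate, via silylated aldol adduct 3 (not isolated)
Conditions: (S)-BINOL (20 mol %), Ti(Oi-Pr)4 (10 mol %), 4 Å MS, Et2O, −20 °C; then TFA, CH2Cl2, 0 °C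
Reagents that add atoms: none
Why: Catalytic asymmetric hetero-Diels–Alder reaction in its Mukaiyama-aldol/cyclisation form, in which the chiral BINOL–titanium complex blocks one face of the aldehyde so that the diene terminus adds to the other and sets C2 as S, after which acid closes the ring with loss of methanol and the silyl group.

Step 2
Reactants: 4 2-methoxy-4-[(2S)-4-oxo-3,4-dihydro-2H-pyran-2-yl]phenyl acetate
Product: 5 4-[(2S)-5-bromo-4-oxo-3,4-dihydro-2H-pyran-2-yl]-2-methoxyphenyl acetate
Conditions: NBS (1.05 equiv), CH2Cl2, 0 °C, dark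
Reagents that add atoms: N-bromosuccinimide, O=C1CCC(=O)N1Br
Why: Electrophilic α-bromination of a vinylogous ester, in which Br+ adds to the nucleophilic C5 and the oxocarbenium ion loses the C5 proton, while the acetoxy-deactivated arene and the C2 centre are not touched under these neutral conditions.

Step 3
Reactants: 6 methyl acetoacetate; 7 prenyl bromide (1-bromo-3-methylbut-2-ene)
Product: 9 methyl 7-methyl-3-oxooct-6-enoate, via acetoacetate dianion 8 (not isolated)
Conditions: NaH, THF, 0 °C; n-BuLi, 0 °C; then 7, 0 °C to rt; 1 M HCl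
Reagents that add atoms: none
Why: γ-Alkylation of a β-keto ester dianion, whose more basic terminal carbanion displaces the allylic bromide by SN2.

Step 4
Reactants: 9 methyl 7-methyl-3-oxooct-6-enoate
Product: 10 methyl 7-methyl-3-(trimethylsilyloxy)octa-2,6-dienoate (2E/2Z mixture, geometry irrelevant later)
Conditions: Me3SiCl, Et3N, hexane, rt
Reagents that add atoms: chlorotrimethylsilane, C[Si](C)(C)Cl
Why: Silyl enol ether formation by O-silylation of the enolised β-keto ester under amine base.

Step 5
Reactants: 10 methyl 7-methyl-3-(trimethylsilyloxy)octa-2,6-dienoate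
Product: 12 1-methoxy-7-methyl-1,3-bis(trimethylsilyloxy)octa-1,3,6-triene (geometric mixture, used crude under argon), via lithium dienolate 11 (not isolated)
Conditions: LDA, THF, −78 °C; Me3SiCl, −78 °C to rt; hexane, filtration under argon
Reagents that add atoms: chlorotrimethylsilane, C[Si](C)(C)Cl
Why: γ-Deprotonation of the β-silyloxy enoate to the ester dienolate and O-silylation (ketene silyl acetal formation), the standard entry to 1,3-bis(silyloxy)dienes.

Step 6
Reactants: 5 4-[(2S)-5-bromo-4-oxo-3,4-dihydro-2H-pyran-2-yl]-2-methoxyphenyl acetate; 12 1-methoxy-7-methyl-1,3-bis(trimethylsilyloxy)octa-1,3,6-triene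
Product: 15 4-[(2S)-5,7-dihydroxy-8-(3-methylbut-2-en-1-yl)-4-oxo-3,4-dihydro-2H-chromen-2-yl]-2-methoxyphenyl acetate, via bromo ketal cycloadduct 13 (not isolated), via 5,7-bis(trimethylsilyl) ether 14 (not isolated)
Conditions: Me3SiOTf (1.1 equiv), CH2Cl2, −78 °C; 12 (1.3 equiv), −78 to −20 °C; i-Pr2NEt (3 equiv), −20 to 20 °C; then 10% aq. citric acid, MeOH, 20 °C
Reagents that add atoms: none
Why: Proposed new method: Me3SiOTf O-silylates the vinylogous ester of 5 to a 5-bromo-4-silyloxy-2H-pyranylium ion, whose oxygen-bearing carbon (future C8a) is attacked by the nucleophilic, prenyl-bearing C4 terminus of 12 (Mukaiyama–Michael addition), and the α-bromo silyl enol ether so formed then closes onto the dialkoxycarbenium carbon left from the ketene acetal (future C5) to give bromo ketal 13, a stepwise ionic [4+2] annulation. The closest known chemistry is the silyl-triflate-mediated addition of 1,3-bis(silyloxy)dienes to chromones through benzopyrylium ions, together with the Diels–Alder/aromatisation of such dienes with haloquinones. The one new ring, the carbocyclic A ring, closes in a 6-(enolexo)-exo-trig mode, C4a attacking C5. Ionisation of the C5 ketal with loss of MeOSiMe3 and γ-deprotonation give a 5,7-bis(silyloxy)cyclohexadiene, from which the amine removes HBr across C8a–C4a in an aromatisation-driven elimination to 14, and mild acid then frees the two phenols. No stereocentre is created, since C4a, C5, C8 and C8a all end sp2, and C2 from step 1 should be retained because the para-acetoxy aryl group gives little support to ionisation of the benzylic C2–O1 bond at low temperature. The selectivity needed, prenyl at C8 and not C6, follows from the matched polarity of the diene (nucleophilic C4) and the pyranylium ion (electrophilic oxygen-bearing carbon), so no choice among equivalent arene positions arises.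

Step 7
Reactants: 15 4-[(2S)-5,7-dihydroxy-8-(3-methylbut-2-en-1-yl)-4-oxo-3,4-dihydro-2H-chromen-2-yl]-2-methoxyphenyl acetate
Product: 16 (2S)-5,7-dihydroxy-2-(4-hydroxy-3-methoxyphenyl)-8-(3-methylbut-2-en-1-yl)-2,3-dihydro-4H-chromen-4-one
Conditions: NH4OAc, MeOH, rt
Reagents that add atoms: none
Why: Neutral ammonium acetate-mediated methanolysis (transesterification) of the aryl acetate, the most electrophilic group present, which avoids both the base that could open the flavanone to its chalcone and the acid that could cyclise the prenyl group onto the 7-hydroxyl.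

Compound list
1 | vanillin acetate (4-formyl-2-methoxyphenyl acetate) | COc1cc(C=O)ccc1OC(C)=O | starting material
2 | (E)-1-methoxy-3-(trimethylsilyloxy)buta-1,3-diene | CO/C=C/C(=C)O[Si](C)(C)C | starting material
3 | 2-methoxy-4-[(1S,4E)-5-methoxy-3-oxo-1-(trimethylsilyloxy)pent-4-en-1-yl]phenyl acetate | CO/C=C/C(=O)C[C@H](O[Si](C)(C)C)c1ccc(OC(C)=O)c(OC)c1 | intermediate (not isolated)
4 | 2-methoxy-4-[(2S)-4-oxo-3,4-dihydro-2H-pyran-2-yl]phenyl acetate | COc1cc([C@@H]2CC(=O)C=CO2)ccc1OC(C)=O | intermediate
5 | 4-[(2S)-5-bromo-4-oxo-3,4-dihydro-2H-pyran-2-yl]-2-methoxyphenyl acetate | COc1cc([C@@H]2CC(=O)C(Br)=CO2)ccc1OC(C)=O | intermediate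
6 | methyl acetoacetate | COC(=O)CC(C)=O | starting material
7 | prenyl bromide (1-bromo-3-methylbut-2-ene) | CC(C)=CCBr | starting material
8 | sodium lithium dianion of methyl acetoacetate | [Na+].[Li+].C=C([O-])C=C([O-])OC | intermediate (not isolated)
9 | methyl 7-methyl-3-oxooct-6-enoate | COC(=O)CC(=O)CCC=C(C)C | intermediate
10 | methyl 7-methyl-3-(trimethylsilyloxy)octa-2,6-dienoate (2E/2Z mixture) | COC(=O)C=C(CCC=C(C)C)O[Si](C)(C)C | intermediate
11 | lithium 1-methoxy-7-methyl-3-(trimethylsilyloxy)octa-1,3,6-trien-1-olate | [Li+].COC([O-])=CC(O[Si](C)(C)C)=CCC=C(C)C | intermediate (not isolated)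
12 | 1-methoxy-7-methyl-1,3-bis(trimethylsilyloxy)octa-1,3,6-triene (geometric mixture) | COC(O[Si](C)(C)C)=CC(O[Si](C)(C)C)=CCC=C(C)C | intermediate
13 | 4-[(2S)-4a-bromo-5-methoxy-8-(3-methylbut-2-en-1-yl)-4-oxo-5,7-bis(trimethylsilyloxy)-3,4,4a,5,8,8a-hexahydro-2H-chromen-2-yl]-2-methoxyphenyl acetate (mixture at C4a, C5, C8, C8a) | COc1cc([C@@H]2CC(=O)C3(Br)C(OC)(O[Si](C)(C)C)C=C(O[Si](C)(C)C)C(CC=C(C)C)C3O2)ccc1OC(C)=O | intermediate (not isolated)
14 | 2-methoxy-4-[(2S)-8-(3-methylbut-2-en-1-yl)-4-oxo-5,7-bis(trimethylsilyloxy)-3,4-dihydro-2H-chromen-2-yl]phenyl acetate | COc1cc([C@@H]2CC(=O)c3c(O[Si](C)(C)C)cc(O[Si](C)(C)C)c(CC=C(C)C)c3O2)ccc1OC(C)=O | intermediate (not isolated)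
15 | 4-[(2S)-5,7-dihydroxy-8-(3-methylbut-2-en-1-yl)-4-oxo-3,4-dihydro-2H-chromen-2-yl]-2-methoxyphenyl acetate | COc1cc([C@@H]2CC(=O)c3c(O)cc(O)c(CC=C(C)C)c3O2)ccc1OC(C)=O | intermediate
16 | (2S)-5,7-dihydroxy-2-(4-hydroxy-3-methoxyphenyl)-8-(3-methylbut-2-en-1-yl)-2,3-dihydro-4H-chromen-4-one | COc1cc([C@@H]2CC(=O)c3c(O)cc(O)c(CC=C(C)C)c3O2)ccc1O | target

Total step count: 7. Longest linear sequence: 5 steps (6 → 9 → 10 → 12 → 15 → 16); the pyranone branch (1 → 4 → 5) joins at step 6.

Steps most likely to fail

Step 6. The sequence may stop after the first C–C bond at the open-chain Michael adduct. The α-bromo-β-dicarbonyl intermediate may also give up bromine as Br+ and expel O1 by β-elimination, opening the pyran ring instead of losing HBr. C2 may racemise if the benzylic C–O bond ionises. The fallback uses known flavanone chemistry and gives up the de novo A ring; it sets out from prenyl bromide 7 and vanillin acetate 1 and comes back at 16. Purchased 2,4,6-trihydroxyacetophenone should be C-prenylated with 7 (DBU, THF) to 1-[2,4,6-trihydroxy-3-(3-methylbut-2-en-1-yl)phenyl]ethanone F1. MOMCl and i-Pr2NEt are expected to protect the 4- and 6-hydroxyls and leave the hindered, chelated hydroxyl next to the prenyl group free, giving 1-[2-hydroxy-4,6-bis(methoxymethoxy)-3-(3-methylbut-2-en-1-yl)phenyl]ethanone F2; any regioisomer is removed here. Claisen–Schmidt condensation of F2 with 1 (KOH, EtOH, the acetate being lost in the basic medium) should give (E)-1-[2-hydroxy-4,6-bis(methoxymethoxy)-3-(3-methylbut-2-en-1-yl)phenyl]-3-(4-hydroxy-3-methoxyphenyl)prop-2-en-1-one F3. NaOAc in refluxing EtOH closes the ring through the only free ortho-hydroxyl (oxa-Michael addition) to racemic 2-(4-hydroxy-3-methoxyphenyl)-5,7-bis(methoxymethoxy)-8-(3-methylbut-2-en-1-yl)-2,3-dihydro-4H-chromen-4-one F4. HCl in MeOH removes the acetals to racemic 5,7-dihydroxy-2-(4-hydroxy-3-methoxyphenyl)-8-(3-methylbut-2-en-1-yl)-2,3-dihydro-4H-chromen-4-one F5, and preparative chiral-phase HPLC delivers the (2S)-enantiomer 16.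

Step 1. Facial selectivity may be insufficient, or of the opposite sense, with this aldehyde under titanium catalysis. The fallback changes the activation mode to hydrogen-bond organocatalysis; it sets out from 1 and comes back at 4. Aldehyde 1 and purchased (E)-1-(dimethylamino)-3-(tert-butyldimethylsilyloxy)buta-1,3-diene are combined under a tetra(1-naphthyl)-TADDOL catalyst (antipode chosen for the 2S product; toluene, −40 °C) in a concerted [4+2] cycloaddition to 4-[(2S)-4-(tert-butyldimethylsilyloxy)-6-(dimethylamino)-3,6-dihydro-2H-pyran-2-yl]-2-methoxyphenyl acetate F6. Acetyl chloride in the same flask then converts F6 to 4.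

Step 7. If the medium drifts basic, C2 may racemise through reversible retro-oxa-Michael opening to the chalcone, or cleavage may stay incomplete. The fallback replaces chemical solvolysis by biocatalysis; it sets out from 15 and comes back at 16. Immobilised Candida antarctica lipase B with n-butanol in tert-butyl methyl ether at 40 °C transfers the acetyl group to butanol under strictly neutral conditions; no new compound is formed on the way.

Further compounds
F1 | step 6 | 1-[2,4,6-trihydroxy-3-(3-methylbut-2-en-1-yl)phenyl]ethanone | CC(=O)c1c(O)cc(O)c(CC=C(C)C)c1O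
F2 | step 6 | 1-[2-hydroxy-4,6-bis(methoxymethoxy)-3-(3-methylbut-2-en-1-yl)phenyl]ethanone | CC(=O)c1c(OCOC)cc(OCOC)c(CC=C(C)C)c1O
F3 | step 6 | (E)-1-[2-hydroxy-4,6-bis(methoxymethoxy)-3-(3-methylbut-2-en-1-yl)phenyl]-3-(4-hydroxy-3-methoxyphenyl)prop-2-en-1-one | COc1cc(/C=C/C(=O)c2c(OCOC)cc(OCOC)c(CC=C(C)C)c2O)ccc1O
F4 | step 6 | racemic 2-(4-hydroxy-3-methoxyphenyl)-5,7-bis(methoxymethoxy)-8-(3-methylbut-2-en-1-yl)-2,3-dihydro-4H-chromen-4-one | COc1cc(C2CC(=O)c3c(OCOC)cc(OCOC)c(CC=C(C)C)c3O2)ccc1O
F5 | step 6 | racemic 5,7-dihydroxy-2-(4-hydroxy-3-methoxyphenyl)-8-(3-methylbut-2-en-1-yl)-2,3-dihydro-4H-chromen-4-one | COc1cc(C2CC(=O)c3c(O)cc(O)c(CC=C(C)C)c3O2)ccc1O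
F6 | step 1 | 4-[(2S)-4-(tert-butyldimethylsilyloxy)-6-(dimethylamino)-3,6-dihydro-2H-pyran-2-yl]-2-methoxyphenyl acetate | COc1cc([C@@H]2CC(O[Si](C)(C)C(C)(C)C)=CC(N(C)C)O2)ccc1OC(C)=O
F0 | step 7 | none | none
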